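**Retrosynthetic overview** (germacrane numbering: ring C1–C10, lactone carbons C11–C13, C14 on C10, C15 on C4)
1. Target 30 ⇐ desilylation, O8 methacrylation, O14 acetylation and tartrate-controlled epoxidation of C1=C10 in macrocyclic diol 23.
2. 23 ⇐ one chromium operation joining enal–lactol 17 and the C4 linchpin 21: C7 serves twice as an allyl nucleophile (C6–C7, then C7–C8), forming the γ-lactone and then the ten-membered carbocycle.
3. 17 ⇐ unmasking of 15 ⇐ B-alkyl Suzuki union (C1–C2) of diene 8 and vinyl iodide 13.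
4. 8 and 13 ⇐ alkoxide-directed anti-carbomagnesiation of two propargylic alcohols, which sets both trisubstituted alkenes.
5. Ring order: γ-lactone and carbocycle together (step 7), epoxide last (step 8).

Assumption: the (S,S) ligand written in step 7 is taken to give Si-face allylation of the enal (6R); if it gives the Re adduct, its enantiomer is used.

**Step 1**
Reactants: 1 3,3-diethoxyprop-1-yne
Product: 6 (2E)-2-(2,2-diethoxyethylidene)but-3-en-1-ol, via alkynol magnesium alkoxide 4 (not isolated), via oxamagnesacycle 5 (not isolated)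
Conditions: EtMgBr, THF, 0 °C to rt; (CH2O)n, 40 °C; CH2=CHMgCl (3 equiv), THF, 65 °C; H2O (pH 7 buffer), 0 °C
Reagents that add atoms: 2 paraformaldehyde, C=O; 3 vinylmagnesium chloride, C=C[Mg]Cl
Why: The alkynyl Grignard adds to formaldehyde and the resulting propargylic magnesium alkoxide directs an anti-carbomagnesiation (Fallis/Duboudin type) that places vinyl on the carbon next to the carbinol carbon and magnesium on the distal carbon in a five-membered chelate, so protonation gives the C4=C5 alkene with C3 and C6 cis.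

**Step 2**
Reactants: 6 (2E)-2-(2,2-diethoxyethylidene)but-3-en-1-ol
Product: 8 tert-butyl{[(2E)-2-(2,2-diethoxyethylidene)but-3-en-1-yl]oxy}diphenylsilane
Conditions: TBDPSCl, imidazole, DMF, 0 °C to rt
Reagents that add atoms: 7 tert-butyl(chloro)diphenylsilane, CC(C)(C)[Si](Cl)(c1ccccc1)c1ccccc1
Why: Standard silylation of the primary allylic alcohol (Corey imidazole protocol), with a silyl group robust enough for the later acetal cleavage and removed last.

**Step 3**
Reactants: 9 prop-2-yn-1-ol
Product: 13 (2Z)-2-(1,3-dioxolan-2-ylmethyl)-3-iodoprop-2-en-1-ol, via vinylmagnesium chelate 12 (not isolated)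
Conditions: EtMgBr (1.0 equiv), THF, 0 °C; 10 (1.6 equiv), CuI (10 mol%), 0 °C to rt; then I2, −40 to 0 °C
Reagents that add atoms: 10 (1,3-dioxolan-2-ylmethyl)magnesium bromide, Br[Mg]CC1OCCO1; 11 iodine, II
Why: Copper-catalysed anti-carbomagnesiation of the propargyl alkoxide (Duboudin–Jousseaume) delivers the alkyl group to C10 and magnesium to C1 cis to the CH2O arm, and iodinolysis with retention gives the (Z)-vinyl iodide that fixes C9 and C2 trans on the later C1=C10 alkene.

**Step 4**
Reactants: 8 tert-butyl{[(2E)-2-(2,2-diethoxyethylidene)but-3-en-1-yl]oxy}diphenylsilane; 13 (2Z)-2-(1,3-dioxolan-2-ylmethyl)-3-iodoprop-2-en-1-ol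
Product: 15 (2Z,6E)-6-{[tert-butyl(diphenyl)silyl]oxymethyl}-2-(1,3-dioxolan-2-ylmethyl)-8,8-diethoxyocta-2,6-dien-1-ol, via alkylborane 14 (not isolated)
Conditions: 9-BBN (1.1 equiv), THF, 0 °C to rt; then 13, Pd(dppf)Cl2 (5 mol%), Ph3As (10 mol%), Cs2CO3, DMF/H2O, rt
Reagents that add atoms: none
Why: 9-BBN hydroborates only the monosubstituted vinyl terminus of the 2-substituted diene (anti-Markovnikov), and the B-alkyl Suzuki–Miyaura coupling with the vinyl iodide proceeds with retention, so both trisubstituted alkenes keep their geometry.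

**Step 5**
Reactants: 15 (2Z,6E)-6-{[tert-butyl(diphenyl)silyl]oxymethyl}-2-(1,3-dioxolan-2-ylmethyl)-8,8-diethoxyocta-2,6-dien-1-ol
Product: 17 (2E,6Z)-3-{[tert-butyl(diphenyl)silyl]oxymethyl}-6-(5-hydroxyoxolan-3-ylidene)hex-2-enal
Conditions: (NH4)2Ce(NO3)6 (5 mol%), MeCN/aq. borate buffer (pH 8), 60 °C
Reagents that add atoms: 16 water, O
Why: Cerium-catalysed acetal hydrolysis at pH 8 (Markó conditions) frees the C6 enal and the C8 aldehyde, and the latter closes at once with the C14 hydroxyl to a five-membered lactol, so only the enal remains a free aldehyde and no strong acid is present to aromatise the lactol or isomerise the enal.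

**Step 6**
Reactants: 18 methyl 2-(bromomethyl)prop-2-enoate
Product: 21 methyl (2Z)-3-bromo-2-(bromomethyl)prop-2-enoate, via tribromo ester 20 (not isolated)
Conditions: Br2, CH2Cl2, rt; then Et3N, 0 °C to rt
Reagents that add atoms: 19 bromine, BrBr
Why: Bromination–dehydrobromination gives the vinyl bromide, whose geometry does not matter because C7 becomes sp3 in step 7.

**Step 7**
Reactants: 17 (2E,6Z)-3-{[tert-butyl(diphenyl)silyl]oxymethyl}-6-(5-hydroxyoxolan-3-ylidene)hex-2-enal; 21 methyl (2Z)-3-bromo-2-(bromomethyl)prop-2-enoate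
Product: 23 (6R,7R,8S)-15-[tert-butyl(diphenyl)silyl]oxy-8,14-dihydroxygermacra-1(10),4,11(13)-trien-12,6-olide, via bromo lactone 22 (not isolated)
Conditions: CrCl2 (30 mol%), (S,S)-1,8-bis(4-isopropyl-4,5-dihydrooxazol-2-yl)-3,6-diphenyl-9H-carbazole (33 mol%), iPr2NEt (35 mol%), Mn powder (4 equiv), Cp2ZrCl2 (2.5 equiv), THF, rt; 17 and 21 (1.3 equiv) added over 12 h (final 5 mM), then 12 h; aq. NaHCO3
Reagents that add atoms: none
Why: Proposed new method: divalent chromium inserts first into the allylic C–Br bond of 21 (vinyl bromides need nickel), and the γ-bromoallyl chromium adds through its bromine-bearing carbon to the only free aldehyde, the enal, on the ligand-controlled Si face (sets C6 as R; closest precedents are Takai-type γ-haloallyl chromium additions and chromium-catalysed asymmetric 2-(alkoxycarbonyl)allylation to α-methylene lactones), the C6 alkoxide, the only one present at this stage, lactonises onto the ester to give 22, whose secondary allylic bromide is reduced again to a butenolide-type, E-locked allyl chromium that adds through C7, anti to the C6 side chain, via a chair Nozaki–Hiyama–Kishi transition state to the aldehyde released from the lactol, setting C7 (R) and C8 (S) as the anti adduct and closing the ten-membered ring (closest precedents are Barbier allylations of 3-(bromomethyl)butenolides and chromium-mediated germacranolide macrocyclisations).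

**Step 8**
Reactants: 23 (6R,7R,8S)-15-[tert-butyl(diphenyl)silyl]oxy-8,14-dihydroxygermacra-1(10),4,11(13)-trien-12,6-olide
Product: 25 (1R,6R,7R,8S,10S)-15-[tert-butyl(diphenyl)silyl]oxy-1,10-epoxy-8,14-dihydroxygermacra-4,11(13)-dien-12,6-olide
Conditions: Ti(OiPr)4 (10 mol%), L-(+)-diethyl tartrate (12 mol%), t-BuOOH (2 equiv), 4 Å MS, CH2Cl2, −20 °C
Reagents that add atoms: 24 tert-butyl hydroperoxide, CC(C)(C)OO
Why: Katsuki–Sharpless asymmetric epoxidation, in which only C1=C10 carries a free allylic hydroxyl and L-(+)-tartrate delivers oxygen to the face that gives the (1R,10S) trans-epoxide (tartrate mnemonic, reagent control), leaving the electron-poor methylene lactone and the silyl-protected C4=C5 alkene untouched.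

**Step 9**
Reactants: 25 (1R,6R,7R,8S,10S)-15-[tert-butyl(diphenyl)silyl]oxy-1,10-epoxy-8,14-dihydroxygermacra-4,11(13)-dien-12,6-olide
Product: 27 (1R,6R,7R,8S,10S)-14-acetoxy-15-[tert-butyl(diphenyl)silyl]oxy-1,10-epoxy-8-hydroxygermacra-4,11(13)-dien-12,6-olide
Conditions: Ac2O (1.2 equiv), 2,4,6-collidine, CH2Cl2, −20 to 0 °C
Reagents that add atoms: 26 acetic anhydride, CC(=O)OC(C)=O
Why: Selective acetylation, since the unhindered primary C14 hydroxyl reacts much faster than the hindered secondary C8 hydroxyl at low temperature.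

**Step 10**
Reactants: 27 (1R,6R,7R,8S,10S)-14-acetoxy-15-[tert-butyl(diphenyl)silyl]oxy-1,10-epoxy-8-hydroxygermacra-4,11(13)-dien-12,6-olide
Product: 29 (1R,6R,7R,8S,10S)-14-acetoxy-15-[tert-butyl(diphenyl)silyl]oxy-1,10-epoxy-8-(2-methylprop-2-enoyloxy)germacra-4,11(13)-dien-12,6-olide
Conditions: methacrylic anhydride (3 equiv), Et3N, DMAP (0.3 equiv), CH2Cl2, 0 °C to rt
Reagents that add atoms: 28 methacrylic anhydride, CC(=C)C(=O)OC(=O)C(C)=C
Why: DMAP-catalysed acyl transfer (Steglich-type acylation) esterifies the remaining secondary hydroxyl without touching the epoxide.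

**Step 11**
Reactants: 29 (1R,6R,7R,8S,10S)-14-acetoxy-15-[tert-butyl(diphenyl)silyl]oxy-1,10-epoxy-8-(2-methylprop-2-enoyloxy)germacra-4,11(13)-dien-12,6-olide
Product: 30 (1R,6R,7R,8S,10S)-14-acetoxy-1,10-epoxy-15-hydroxy-8-(2-methylprop-2-enoyloxy)germacra-4,11(13)-dien-12,6-olide
Conditions: HF·pyridine, pyridine, THF, 0 °C to rt
Reagents that add atoms: none
Why: Fluoride desilylation under buffered, non-basic conditions cleaves only the Si–O bond, so the epoxide, the three esters and both Michael acceptors survive and the target is released.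

**Compound list**
1 | 3,3-diethoxyprop-1-yne | C#CC(OCC)OCC | starting material
2 | paraformaldehyde (formaldehyde source) | C=O | starting material
3 | vinylmagnesium chloride | C=C[Mg]Cl | starting material
4 | bromomagnesium 4,4-diethoxybut-2-yn-1-olate | CCOC(OCC)C#CC[O-].[Mg+2].[Br-] | intermediate
5 | 3-(diethoxymethyl)-4-vinyl-2,5-dihydro-1,2-oxamagnesole | C=CC1=C(C(OCC)OCC)[Mg]OC1 | intermediate
6 | (2E)-2-(2,2-diethoxyethylidene)but-3-en-1-ol | OC/C(C=C)=C/C(OCC)OCC | intermediate
7 | tert-butyl(chloro)diphenylsilane | CC(C)(C)[Si](Cl)(c1ccccc1)c1ccccc1 | starting material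
8 | tert-butyl{[(2E)-2-(2,2-diethoxyethylidene)but-3-en-1-yl]oxy}diphenylsilane | CCOC(OCC)/C=C(/CO[Si](C(C)(C)C)(c1ccccc1)c1ccccc1)C=C | intermediate
9 | prop-2-yn-1-ol | C#CCO | starting material
10 | (1,3-dioxolan-2-ylmethyl)magnesium bromide | Br[Mg]CC1OCCO1 | starting material
11 | iodine | II | starting material
12 | 4-(1,3-dioxolan-2-ylmethyl)-2,5-dihydro-1,2-oxamagnesole | [Mg]1OCC(CC2OCCO2)=C1 | intermediate
13 | (2Z)-2-(1,3-dioxolan-2-ylmethyl)-3-iodoprop-2-en-1-ol | OC/C(CC1OCCO1)=C\I | intermediate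
14 | 9-[(3E)-3-{[tert-butyl(diphenyl)silyl]oxymethyl}-5,5-diethoxypent-3-en-1-yl]-9-borabicyclo[3.3.1]nonane | CCOC(OCC)/C=C(/CO[Si](C(C)(C)C)(c1ccccc1)c1ccccc1)CCB1C2CCCC1CCC2 | intermediate
15 | (2Z,6E)-6-{[tert-butyl(diphenyl)silyl]oxymethyl}-2-(1,3-dioxolan-2-ylmethyl)-8,8-diethoxyocta-2,6-dien-1-ol | CCOC(OCC)/C=C(/CO[Si](C(C)(C)C)(c1ccccc1)c1ccccc1)CC/C=C(\CO)CC1OCCO1 | intermediate
16 | water | O | starting material
17 | (2E,6Z)-3-{[tert-butyl(diphenyl)silyl]oxymethyl}-6-(5-hydroxyoxolan-3-ylidene)hex-2-enal (lactol anomers) | O=C/C=C(/CO[Si](C(C)(C)C)(c1ccccc1)c1ccccc1)CC/C=C1\COC(O)C1 | intermediate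
18 | methyl 2-(bromomethyl)prop-2-enoate | C=C(CBr)C(=O)OC | starting material
19 | bromine | BrBr | starting material
20 | methyl 2,3-dibromo-2-(bromomethyl)propanoate | COC(=O)C(Br)(CBr)CBr | intermediate
21 | methyl (2Z)-3-bromo-2-(bromomethyl)prop-2-enoate | COC(=O)/C(CBr)=C/Br | intermediate
22 | (5R)-4-bromo-5-[(1E,5Z)-2-{[tert-butyl(diphenyl)silyl]oxymethyl}-5-(5-hydroxyoxolan-3-ylidene)pent-1-en-1-yl]-3-methylideneoxolan-2-one (epimers at C4 and at the lactol carbon) | C=C1C(Br)[C@@H](/C=C(/CO[Si](C(C)(C)C)(c2ccccc2)c2ccccc2)CC/C=C2\COC(O)C2)OC1=O | intermediate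
23 | (6R,7R,8S)-15-[tert-butyl(diphenyl)silyl]oxy-8,14-dihydroxygermacra-1(10),4,11(13)-trien-12,6-olide (C9/C2 trans on C1=C10, C3/C6 cis on C4=C5) | O[C@H]1C/C(CO)=C/CC/C(CO[Si](C(C)(C)C)(c3ccccc3)c3ccccc3)=C\[C@H]2OC(=O)C(=C)[C@H]12 | intermediate
24 | tert-butyl hydroperoxide | CC(C)(C)OO | starting material
25 | (1R,6R,7R,8S,10S)-15-[tert-butyl(diphenyl)silyl]oxy-1,10-epoxy-8,14-dihydroxygermacra-4,11(13)-dien-12,6-olide | O[C@H]1C[C@@]2(CO)O[C@@H]2CC/C(CO[Si](C(C)(C)C)(c3ccccc3)c3ccccc3)=C\[C@H]2OC(=O)C(=C)[C@H]12 | intermediate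
26 | acetic anhydride | CC(=O)OC(C)=O | starting material
27 | (1R,6R,7R,8S,10S)-14-acetoxy-15-[tert-butyl(diphenyl)silyl]oxy-1,10-epoxy-8-hydroxygermacra-4,11(13)-dien-12,6-olide | O[C@H]1C[C@@]2(COC(C)=O)O[C@@H]2CC/C(CO[Si](C(C)(C)C)(c3ccccc3)c3ccccc3)=C\[C@H]2OC(=O)C(=C)[C@H]12 | intermediate
28 | methacrylic anhydride | CC(=C)C(=O)OC(=O)C(C)=C | starting material
29 | (1R,6R,7R,8S,10S)-14-acetoxy-15-[tert-butyl(diphenyl)silyl]oxy-1,10-epoxy-8-(2-methylprop-2-enoyloxy)germacra-4,11(13)-dien-12,6-olide | C=C(C)C(=O)O[C@H]1C[C@@]2(COC(C)=O)O[C@@H]2CC/C(CO[Si](C(C)(C)C)(c3ccccc3)c3ccccc3)=C\[C@H]2OC(=O)C(=C)[C@H]12 | intermediate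
30 | CNP0306006.2, (1R,6R,7R,8S,10S)-14-acetoxy-1,10-epoxy-15-hydroxy-8-(2-methylprop-2-enoyloxy)germacra-4,11(13)-dien-12,6-olide | C=C(C)C(=O)O[C@H]1C[C@@]2(COC(C)=O)O[C@@H]2CC/C(CO)=C\[C@H]2OC(=O)C(=C)[C@H]12 | target

**Totals**
Total step count: 11.
Longest linear sequence: 9 steps (steps 1, 2, 4, 5, 7, 8, 9, 10, 11, from 3,3-diethoxyprop-1-yne).

**Steps most likely to fail and fallbacks**

Step 7. Three things must work in one flask: ligand control at C6, lactonisation before the second chromium insertion, and the ten-membered ring closure without oligomerisation or pinacol coupling of the enal. The fallback sets out from 17 and comes back at 23. The lactone is first made separately by an asymmetric NiCl2/CrCl2 alkenylation of the enal of 17 with methyl (2Z)-2-(acetoxymethyl)-3-iodoprop-2-enoate, using a chiral sulfonamide ligand for Si-face addition. The (Z)-γ-hydroxy enoate lactonises spontaneously to the acetoxymethyl butenolide F1. The ring is then closed by a palladium/indium umpolung allylation (Pd(PPh3)4, InI, THF, high dilution): zerovalent palladium ionises the allylic acetate, indium monoiodide converts the π-allyl complex into an allylindium, and this adds through C7, anti to the C6 side chain, to the lactol aldehyde, giving 23.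

Step 4. Hydroboration of the 2-substituted diene may give regioisomers or double addition, and the alkylborane must couple cleanly with a vinyl iodide that carries a free hydroxyl. The fallback sets out from 8 and comes back at 15. Compound 8 is hydroborated with 9-BBN and the alkylborane is iodinated (I2, NaOMe) to the homoallylic iodide F2, which can be purified. F2 is then coupled with the vinylmagnesium chelate 12 of step 3, used before its iodine quench, under Li2CuCl4 catalysis (Kochi-type sp2–sp3 coupling, retention at C1). Aqueous work-up gives 15 directly.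

Step 8. The tartrate-controlled epoxidation may be mismatched with the facial bias of the macrocycle or slowed by the second free hydroxyl. The fallback sets out from 23 and comes back at 29. The primary allylic hydroxyl is acetylated first (Ac2O, collidine, −20 °C) to the 14-O-acetate F3, and the C8 hydroxyl is esterified with methacrylic anhydride/DMAP to the 8-O-methacrylate F4. The only unhindered, non-conjugated trisubstituted alkene, C1=C10, is then epoxidised with the D-fructose-derived Shi ketone and 2KHSO5·KHSO4·K2SO4 in K2CO3-buffered MeCN/dimethoxymethane/H2O at 0 °C. This reagent-controlled dioxirane needs no directing hydroxyl and its spiro transition state favours the (1R,10S) epoxide, giving 29.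

**Further compounds**
F1 | step 7 | (5R)-3-(acetoxymethyl)-5-[(1E,5Z)-2-{[tert-butyl(diphenyl)silyl]oxymethyl}-5-(5-hydroxyoxolan-3-ylidene)pent-1-en-1-yl]furan-2(5H)-one | CC(=O)OCC1=C[C@@H](/C=C(/CO[Si](C(C)(C)C)(c2ccccc2)c2ccccc2)CC/C=C2\COC(O)C2)OC1=O
F2 | step 4 | tert-butyl{[(2E)-4,4-diethoxy-2-(2-iodoethyl)but-2-en-1-yl]oxy}diphenylsilane | CCOC(OCC)/C=C(/CO[Si](C(C)(C)C)(c1ccccc1)c1ccccc1)CCI
F3 | step 8 | (6R,7R,8S)-14-acetoxy-15-[tert-butyl(diphenyl)silyl]oxy-8-hydroxygermacra-1(10),4,11(13)-trien-12,6-olide | O[C@H]1C/C(COC(C)=O)=C/CC/C(CO[Si](C(C)(C)C)(c3ccccc3)c3ccccc3)=C\[C@H]2OC(=O)C(=C)[C@H]12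
F4 | step 8 | (6R,7R,8S)-14-acetoxy-15-[tert-butyl(diphenyl)silyl]oxy-8-(2-methylprop-2-enoyloxy)germacra-1(10),4,11(13)-trien-12,6-olide | C=C(C)C(=O)O[C@H]1C/C(COC(C)=O)=C/CC/C(CO[Si](C(C)(C)C)(c3ccccc3)c3ccccc3)=C\[C@H]2OC(=O)C(=C)[C@H]12
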